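(Readings and results are calculated from invented constants; the scatter is artificial.)

**Decisive number.** One figure places each flask on its curve of target: N, the dose it receives (substrate concentration times time) over the dose at which target tops out at its temperature, a Damköhler number. I read N below one as still climbing and N well above one as falling.

| setting | Thursday's | Wednesday's | teal | grey | green |
|---|---|---|---|---|---|
| substrate | 15 mM | 34 mM | 23 mM | 23 mM | 23 mM |
| partner | 2 equiv | 2 equiv | 2.00 equiv | 2.00 equiv | 2.00 equiv |
| temperature | 10 °C | 32 °C | 20 °C | 40 °C | 0 °C |
| remark | run made earlier | run made earlier |  |  |  |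
| time |  |  | 4.0 min | 4.0 min | 4.0 min |

Thursday's run (percent of the substrate charged)

| time / min | target / % |
|---|---|
| 0.333 | 3.1 |
| 1.00 | 14.1 |
| 1.50 | 20.4 |
| 2.50 | 29.8 |
| 4.00 | 36.7 |
| 5.00 | 38.3 |
| 6.00 | 38.6 |

Wednesday's run (percent of the substrate charged)

| time / s | target / % |
|---|---|
| 15.0 | 25.9 |
| 30.0 | 33.6 |
| 50.0 | 34.1 |
| 80.0 | 29.2 |
| 90.0 | 28.4 |
| 120 | 23.1 |

(readings scatter by 0.5 percentage points)

* the flask that comes out highest in amount of target, in percent of the substrate charged, or "all alike" when all lie within 1.5 percentage points (teal / grey / green / all alike)
* target at the end, in percent of the substrate charged, teal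
* target at the end, in percent of the substrate charged, grey
* target at the end, in percent of the substrate charged, green

**Peak dose.** Wednesday's target tops out at 34.1% of the charge near 50.0 s, while Thursday's reaches 38.6% at 6.00 min, flat by its last reading. With partner at fixed equivalents I take the start as bimolecular, so time counts multiplied by concentration. From Thursday's run to Wednesday's the peak dose shrinks to 0.315 of itself, and I spread that factor evenly over the degrees. Green's share of its peak dose comes to N = 0.604. Teal gets 1.73, and grey gets 4.94, the furthest along.

**One enough?** Not for heights. Wednesday's run stands at 0.760 of its top at N = 0.300, but Thursday's needs N = 0.417 to stand at 0.772, so equal N does not mean equal height. I therefore commit to sides: green still climbing at the end, teal past its top, grey far past it and lowest. Green against teal stays open.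

**The forecast.** It names teal at 31%, with grey at 4% and green at 24%, adding that “green is not far behind”.

**The result.** The flask gives teal: teal 33.4%, grey 4.91%, green 30.2%.

    substrate + partner → intermediate + by-product (k = 32.0 /M/min, Ea = 41.0 kJ/mol)
    intermediate ⇌ target (K = 1.10, k = 5.30 /min, Ea = 86.0 kJ/mol, ΔH = −3.00 kJ/mol)
    intermediate ⇌ isomer of the product (K = 12.0, k = 0.250 /min, Ea = 78.0 kJ/mol, ΔH = 3.00 kJ/mol)
    crystals ⇌ by-product, rate k4*(cs4 - [by-product]) while solid is left; crystals form when [by-product] > cs4 (solubility = 1.10 mM, k = 8.90 /min)
    intermediate → decomposed reagent (k = 0.0440 /min, Ea = 89.0 kJ/mol)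
    (constants at 20 °C)

Green's N of 0.604 lies below one, and green's target did climb, from 14.9% after 2.00 min to 30.2% after 4.00 min.

**Green, longer.** Left until 6.0 min, green has N = 0.907, still below one, so I read target there as still climbing and higher than at the asked time. The computed value is 38.8%.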